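## Retrosynthetic overview

1. The aryl hydrogen sulfate comes from monosulfation of a mirror-symmetric tetrahydroxyarene, itself the reduced form of a 3-alkyl-2,5-dihydroxy-1,4-benzoquinone.
2. The C11–aryl bond is made by a light-driven decarboxylative radical C–H alkylation of 2,5-dihydroxy-1,4-benzoquinone with 9-epi-homodrim-7-en-12-oic acid.
3. C9 (H cis to the C10 methyl) and the 7(8)-alkene are set together by reductive 1,3-transposition of a 7-oxo-8(9)-ene tosylhydrazone (suprafacial allylic-diazene H transfer).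
4. The enone comes from allylic oxidation of the 8(9)-ene ester obtained by acid methanolysis of (+)-sclareolide.
5. No ring is built: rings A and B (with C5 and C10) are bought in sclareolide, its lactone ring is opened first, and the six-membered quinone ring is bought.

Assumption: the SMILES is taken at face value, i.e. (5S,9R,10S) in drimane numbering – a 9-epi-drim-7-ene with the CH2Ar arm alpha (trans to the C10 methyl) – and the sulfate is isolated as the free hydrogen sulfate.

## Route

Step 1
Reactants: 1 (+)-sclareolide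
Product: 2 methyl 2-[(4aS,8aS)-2,5,5,8a-tetramethyl-3,4,4a,5,6,7,8,8a-octahydronaphthalen-1-yl]acetate (methyl homodrim-8-en-12-oate)
Conditions: conc. H2SO4, MeOH, reflux, 48 h
Reagents that add atoms: methanol, CO
Why: Acid-catalysed lactone methanolysis and E1 dehydration through the tertiary C8 cation equilibrate under thermodynamic control to the tetrasubstituted 8(9)-alkene ester, deliberately erasing C9 while C5 and C10 (bought with 1) stay untouched.

Step 2
Reactants: 2 methyl homodrim-8-en-12-oate
Product: 3 methyl 2-[(4aS,8aS)-2,5,5,8a-tetramethyl-3-oxo-3,4,4a,5,6,7,8,8a-octahydronaphthalen-1-yl]acetate (methyl 7-oxohomodrim-8-en-12-oate)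
Conditions: CrO3, AcOH/H2O, rt
Reagents that add atoms: chromium trioxide, O=[Cr](=O)=O
Why: Chromium-mediated allylic oxidation attacks the only ring allylic methylene (C7) in preference to the primary C12 methyl and the electron-poor, ester-flanked C11, giving the enone without touching a stereocentre.

Step 3
Reactants: 3 methyl 7-oxohomodrim-8-en-12-oate
Product: 4 methyl 2-[(4aS,8aS)-2,5,5,8a-tetramethyl-3-(2-tosylhydrazinylidene)-3,4,4a,5,6,7,8,8a-octahydronaphthalen-1-yl]acetate (tosylhydrazone of 3)
Conditions: TsNHNH2, cat. AcOH, EtOH, reflux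
Reagents that add atoms: p-toluenesulfonyl hydrazide, Cc1ccc(cc1)S(=O)(=O)NN
Why: Acid-catalysed tosylhydrazone formation at the C7 ketone installs the nitrogen handle for reductive alkene transposition; no stereocentre is affected.

Step 4
Reactants: 4 tosylhydrazone of 3
Product: 7 methyl 2-[(1R,4aS,8aS)-2,5,5,8a-tetramethyl-1,4,4a,5,6,7,8,8a-octahydronaphthalen-1-yl]acetate (methyl 9-epi-homodrim-7-en-12-oate), via N-boryl hydrazide 5 (not isolated), via allylic diazene 6 (not isolated)
Conditions: catecholborane, CHCl3, 0 °C to rt; then NaOAc·3H2O, reflux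
Reagents that add atoms: none
Why: Kabalka reductive transposition, in which catecholborane delivers hydride to C7 of the C=N from the alpha (axial) face as in the steroid 4-en-3-one series (which gives the 5-beta product), and the derived 7-beta diazene then passes its N–H hydrogen suprafacially to C9 on the beta face with loss of N2, moving the alkene to C7=C8 and setting C9 as R (H-9 cis to the C10 methyl, to be confirmed by NOE) under control of the bought C10 centre.

Step 5
Reactants: 7 methyl 9-epi-homodrim-7-en-12-oate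
Product: 8 2-[(1R,4aS,8aS)-2,5,5,8a-tetramethyl-1,4,4a,5,6,7,8,8a-octahydronaphthalen-1-yl]acetic acid (9-epi-homodrim-7-en-12-oic acid)
Conditions: LiOH, THF/MeOH/H2O, 50 °C; then 1 M HCl to pH 3–4, 0 °C
Reagents that add atoms: lithium hydroxide, [Li+].[OH-]
Why: Saponification of an unhindered methyl ester, where C9 is not alpha to the carbonyl and so cannot epimerise, and cold mild acidification avoids lactonisation onto the 7(8)-alkene.

Step 6
Reactants: 8 9-epi-homodrim-7-en-12-oic acid; 9 2,5-dihydroxy-1,4-benzoquinone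
Product: 11 2,5-dihydroxy-3-{[(1R,4aS,8aS)-2,5,5,8a-tetramethyl-1,4,4a,5,6,7,8,8a-octahydronaphthalen-1-yl]methyl}cyclohexa-2,5-diene-1,4-dione, via Barton ester 10 (not isolated)
Conditions: N-hydroxypyridine-2-thione, DCC, cat. DMAP, CH2Cl2, 0 °C, dark; then 9 (5 equiv), CH2Cl2/1,4-dioxane, 450 nm LEDs, 10 °C, Ar
Reagents that add atoms: none
Why: Proposed new method: visible-light N–O homolysis of the in-situ thiohydroxamate (Barton) ester gives CO2, the primary C11 radical and a 2-pyridylthiyl radical, the nucleophilic C11 radical adds to the unsubstituted C3–H carbon of the electron-poor quinone 9, and the semiquinone-type adduct radical is re-oxidised by the thiyl radical (H-atom transfer, or S-transfer then loss of pyridine-2-thiol), so the free hydroxyquinone is alkylated redox-neutrally with C9 untouched; the closest known reactions are the Barton–Zard addition of thiohydroxamate-ester radicals to benzo- and naphthoquinones and Fieser's peroxide alkylation of 2,5-dihydroxybenzoquinone, but a free dihydroxyquinone has not been used as acceptor in a Barton-ester photolysis.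

Step 7
Reactants: 11 alkylated dihydroxyquinone
Product: 13 2,4,5-trihydroxy-3-{[(1R,4aS,8aS)-2,5,5,8a-tetramethyl-1,4,4a,5,6,7,8,8a-octahydronaphthalen-1-yl]methyl}phenyl hydrogen sulfate (target, CNP0445131.2), via tetrahydroxyarene 12 (not isolated)
Conditions: Na2S2O4, EtOAc/H2O, rt, Ar; dry, concentrate; then SO3·pyridine (1.0 equiv), pyridine/DMF, −20 to 0 °C; Dowex 50W (H+ form), 0 °C, lyophilise
Reagents that add atoms: sulfur trioxide–pyridine complex, [O-]S(=O)(=O)[n+]1ccccc1
Why: Dithionite reduction gives the mirror-symmetric tetrahydroxyarene, whose two hydroxyls meta to the benzylic carbon are equivalent and far less hindered than the two ortho to the bulky drimanylmethyl arm, so one equivalent of SO3·pyridine (phenol O-sulfation) at low temperature gives the single monosulfate without affecting a stereocentre.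

## Compound list

1 | (+)-sclareolide, (3aR,5aS,9aS,9bR)-3a,6,6,9a-tetramethyl-decahydronaphtho[2,1-b]furan-2(1H)-one | C[C@]12CCCC(C)(C)[C@@H]1CC[C@@]1(C)OC(=O)C[C@H]21 | starting material
2 | methyl 2-[(4aS,8aS)-2,5,5,8a-tetramethyl-3,4,4a,5,6,7,8,8a-octahydronaphthalen-1-yl]acetate | COC(=O)CC1=C(C)CC[C@H]2C(C)(C)CCC[C@]12C | intermediate
3 | methyl 2-[(4aS,8aS)-2,5,5,8a-tetramethyl-3-oxo-3,4,4a,5,6,7,8,8a-octahydronaphthalen-1-yl]acetate | COC(=O)CC1=C(C)C(=O)C[C@H]2C(C)(C)CCC[C@]12C | intermediate
4 | tosylhydrazone of 3 (C=N geometry not defined) | COC(=O)CC1=C(C)C(=NNS(=O)(=O)c3ccc(C)cc3)C[C@H]2C(C)(C)CCC[C@]12C | intermediate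
5 | N-(1,3,2-benzodioxaborol-2-yl)-N'-tosyl hydrazide at C7, nitrogen 7-beta (3S) | COC(=O)CC1=C(C)[C@@H](N(NS(=O)(=O)c3ccc(C)cc3)B3Oc4ccccc4O3)C[C@H]2C(C)(C)CCC[C@]12C | intermediate
6 | 7-beta allylic diazene (3S) | COC(=O)CC1=C(C)[C@@H](N=N)C[C@H]2C(C)(C)CCC[C@]12C | intermediate
7 | methyl 2-[(1R,4aS,8aS)-2,5,5,8a-tetramethyl-1,4,4a,5,6,7,8,8a-octahydronaphthalen-1-yl]acetate | CC1=CC[C@H]2C(C)(C)CCC[C@]2(C)[C@@H]1CC(=O)OC | intermediate
8 | 2-[(1R,4aS,8aS)-2,5,5,8a-tetramethyl-1,4,4a,5,6,7,8,8a-octahydronaphthalen-1-yl]acetic acid | CC1=CC[C@H]2C(C)(C)CCC[C@]2(C)[C@@H]1CC(=O)O | intermediate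
9 | 2,5-dihydroxy-1,4-benzoquinone | O=C1C=C(O)C(=O)C=C1O | starting material
10 | 2-thioxopyridin-1(2H)-yl ester of 8 (Barton ester) | CC1=CC[C@H]2C(C)(C)CCC[C@]2(C)[C@@H]1CC(=O)ON1C=CC=CC1=S | intermediate
11 | 2,5-dihydroxy-3-{[(1R,4aS,8aS)-2,5,5,8a-tetramethyl-1,4,4a,5,6,7,8,8a-octahydronaphthalen-1-yl]methyl}cyclohexa-2,5-diene-1,4-dione | CC1=CC[C@H]2C(C)(C)CCC[C@]2(C)[C@@H]1CC1=C(O)C(=O)C=C(O)C1=O | intermediate
12 | 3-{[(1R,4aS,8aS)-2,5,5,8a-tetramethyl-1,4,4a,5,6,7,8,8a-octahydronaphthalen-1-yl]methyl}benzene-1,2,4,5-tetrol | CC1=CC[C@H]2C(C)(C)CCC[C@]2(C)[C@@H]1Cc1c(O)c(O)cc(O)c1O | intermediate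
13 | 2,4,5-trihydroxy-3-{[(1R,4aS,8aS)-2,5,5,8a-tetramethyl-1,4,4a,5,6,7,8,8a-octahydronaphthalen-1-yl]methyl}phenyl hydrogen sulfate | CC1=CC[C@H]2C(C)(C)CCC[C@]2(C)[C@@H]1Cc1c(O)c(O)cc(OS(=O)(=O)O)c1O | target

## Step count and risks

Total steps: 7. Longest linear sequence: 7 (from 1).

Steps most likely to fail:

Step 6 (new light-driven quinone alkylation). The C11 radical may be captured by the thiohydroxamate ester instead of the quinone, or pyridine-2-thiol may add to the quinone. The fallback sets out from acid 8 and comes back at 11 using Fieser's thermal peroxide alkylation of hydroxyquinones, which is known for 9 itself. Acid 8 is coupled with H2O2 (DCC, Et2O, 0 °C) to the symmetrical diacyl peroxide bis{2-[(1R,4aS,8aS)-2,5,5,8a-tetramethyl-1,4,4a,5,6,7,8,8a-octahydronaphthalen-1-yl]acetyl} peroxide F1. This is decomposed in AcOH at 95 °C with excess 9 to give 11, one acyl half being returned as acid 8.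

Step 4 (facial selectivity of hydride delivery at C7). Attack from the beta face would give the natural 9-alpha-H ester. The fallback sets out from enone 3 and comes back at 7 through an intermediate whose C7 configuration can be assigned and corrected:
- Luche reduction (NaBH4, CeCl3·7H2O, MeOH, −20 °C) gives the 7-beta allylic alcohol methyl 2-[(3S,4aS,8aS)-3-hydroxy-2,5,5,8a-tetramethyl-3,4,4a,5,6,7,8,8a-octahydronaphthalen-1-yl]acetate F2, checked by NOE.
- Mitsunobu reaction with formic acid (PPh3, DIAD, THF) inverts it to the 7-alpha formate methyl 2-[(3R,4aS,8aS)-3-(formyloxy)-2,5,5,8a-tetramethyl-3,4,4a,5,6,7,8,8a-octahydronaphthalen-1-yl]acetate F3. If the Luche product is already 7-alpha, it is simply formylated.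
- Tsuji–Mandai hydrogenolysis (Pd(OAc)2, PBu3, dioxane, reflux) gives 7. Zerovalent palladium ionises anti to the formate, placing the metal on the beta face, and the palladium hydride formed on CO2 loss is delivered to the more substituted terminus C9 on that face.

Step 7 (mono- and regioselective sulfation of an air-sensitive tetrol). The fallback sets out from 11 and comes back at 13 by introducing the sulfate as a neutral, chromatographable diester. Compound 11 is reduced as before to 12 and treated at −78 °C with 2,2,2-trichloroethyl chlorosulfate (1.0 equiv, Et3N, cat. DMAP, THF). This gives 2,4,5-trihydroxy-3-{[(1R,4aS,8aS)-2,5,5,8a-tetramethyl-1,4,4a,5,6,7,8,8a-octahydronaphthalen-1-yl]methyl}phenyl 2,2,2-trichloroethyl sulfate F4, separable on silica from bis-sulfated and more hindered regioisomeric material. Zinc dust with HCO2NH4 in MeOH, then H+ exchange, releases 13.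

## Further compounds

F1 | step 6 | bis{2-[(1R,4aS,8aS)-2,5,5,8a-tetramethyl-1,4,4a,5,6,7,8,8a-octahydronaphthalen-1-yl]acetyl} peroxide | CC1=CC[C@H]2C(C)(C)CCC[C@]2(C)[C@@H]1CC(=O)OOC(=O)C[C@@H]1C(C)=CC[C@H]2C(C)(C)CCC[C@]12C
F2 | step 4 | methyl 2-[(3S,4aS,8aS)-3-hydroxy-2,5,5,8a-tetramethyl-3,4,4a,5,6,7,8,8a-octahydronaphthalen-1-yl]acetate | COC(=O)CC1=C(C)[C@@H](O)C[C@H]2C(C)(C)CCC[C@]12C
F3 | step 4 | methyl 2-[(3R,4aS,8aS)-3-(formyloxy)-2,5,5,8a-tetramethyl-3,4,4a,5,6,7,8,8a-octahydronaphthalen-1-yl]acetate | COC(=O)CC1=C(C)[C@H](OC=O)C[C@H]2C(C)(C)CCC[C@]12C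
F4 | step 7 | 2,4,5-trihydroxy-3-{[(1R,4aS,8aS)-2,5,5,8a-tetramethyl-1,4,4a,5,6,7,8,8a-octahydronaphthalen-1-yl]methyl}phenyl 2,2,2-trichloroethyl sulfate | CC1=CC[C@H]2C(C)(C)CCC[C@]2(C)[C@@H]1Cc1c(O)c(O)cc(OS(=O)(=O)OCC(Cl)(Cl)Cl)c1O
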